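**Plan**
- Cuts: the four O-benzyl groups; C2''–C1''' of flavanone II (conjugate arylation of a chromone); in flavanone I both bonds that tie ring C to ring A, C4–C4a and O1–C8a; the diaryl ether C–O bond.
- Enabling feature: ring C of unit I, O1–C2(Ar)–C3H2–C4(=O), is a 3-aryl-3-hydroxypropanoic acid closed on itself (a β-lactone, four atoms). The ortho carbons C4a/C8a of the phloroglucinol-type ring A are inserted into its acyl–O bond. C8a lies ortho to the C4 acyl group, so a fluorine there can be displaced by the C2 oxide.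
- Forward order: diaryl ether, β-keto ester, (S)-carbinol, four-membered lactone, expansion to the six-membered pyranone of unit I (ring A attached in the same step), C–B bond, pyranone ring of unit II by 1,4-arylation, debenzylation.
- Stereochemistry: both centres of the target are (S). C2 comes from a catalytic asymmetric transfer hydrogenation and is carried with retention through lactonisation and ring expansion; C2'' comes from a chiral rhodium catalyst.

Key step: step 8

Assumption: in step 11 an (S)-configured atropisomeric bisphosphine is taken to deliver the aryl group to the chromone face that gives the (2S)-flavanone, as (S)-BINAP does for 2-cyclohexenone; if the opposite sense were found, the (R)-ligand would be used.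

**Step 1**
Reactants: 1 3',4'-dihydroxyacetophenone
Product: 2 1-[4-(benzyloxy)-3-hydroxyphenyl]ethan-1-one
Conditions: BnBr (1.05 equiv), K2CO3 (1.1 equiv), DMF, 25 °C
Reagents that add atoms: benzyl bromide, BrCc1ccccc1
Why: the 4-OH, para to the acetyl group, is the more acidic phenol, so one equivalent of base gives the 4-phenoxide, which is benzylated selectively (Williamson ether synthesis).

**Step 2**
Reactants: 2 1-[4-(benzyloxy)-3-hydroxyphenyl]ethan-1-one; 3 (4-bromophenyl)boronic acid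
Product: 4 1-[4-(benzyloxy)-3-(4-bromophenoxy)phenyl]ethan-1-one
Conditions: Cu(OAc)2 (20 mol %), pyridine, 4 Å MS, CH2Cl2, O2 (1 atm), 25 °C
Reagents that add atoms: none
Why: Chan–Lam O-arylation couples the remaining guaiacol-type phenol with the arylboronic acid at room temperature and leaves the C–Br bond, needed in step 9, untouched.

**Step 3**
Reactants: 4 1-[4-(benzyloxy)-3-(4-bromophenoxy)phenyl]ethan-1-one
Product: 5 ethyl 3-[4-(benzyloxy)-3-(4-bromophenoxy)phenyl]-3-oxopropanoate
Conditions: NaH (2 equiv), (EtO)2CO, THF, 65 °C; aq HCl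
Reagents that add atoms: diethyl carbonate, CCOC(=O)OCC
Why: crossed Claisen condensation of the methyl ketone enolate with diethyl carbonate, driven by deprotonation of the β-keto ester formed.

**Step 4**
Reactants: 5 ethyl 3-[4-(benzyloxy)-3-(4-bromophenoxy)phenyl]-3-oxopropanoate
Product: 6 ethyl (3S)-3-[4-(benzyloxy)-3-(4-bromophenoxy)phenyl]-3-hydroxypropanoate
Conditions: RuCl(p-cymene)[(S,S)-TsDPEN] (1 mol %), HCO2H/Et3N 5:2, DMF, 40 °C
Reagents that add atoms: none
Why: Noyori asymmetric transfer hydrogenation of an aryl β-keto ester; the (S,S)-catalyst should deliver hydride to the aryl ketone in the sense known for acetophenone (CH/π-controlled transition state) and so set the (S)-carbinol centre, the future C2.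

**Step 5**
Reactants: 6 ethyl (3S)-3-[4-(benzyloxy)-3-(4-bromophenoxy)phenyl]-3-hydroxypropanoate
Product: 7 (3S)-3-[4-(benzyloxy)-3-(4-bromophenoxy)phenyl]-3-hydroxypropanoic acid
Conditions: LiOH, THF/H2O, 0 °C; aq HCl
Reagents that add atoms: lithium hydroxide, [Li+].[OH-]
Why: mild saponification; at 0 °C the β-hydroxy ester should not undergo retro-aldol cleavage and the carbinol centre is not touched.

**Step 6**
Reactants: 7 (3S)-3-[4-(benzyloxy)-3-(4-bromophenoxy)phenyl]-3-hydroxypropanoic acid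
Product: 8 (4S)-4-[4-(benzyloxy)-3-(4-bromophenoxy)phenyl]oxetan-2-one
Conditions: BOP-Cl, Et3N, CH2Cl2 (high dilution), 0 °C; rapid filtration through Et3N-deactivated silica, used at once
Reagents that add atoms: none
Why: β-lactonisation by carboxyl activation (mixed phosphinic anhydride) and 4-exo-trig attack of the hydroxyl group on the activated acyl carbon, so the C–O bond at the stereocentre is kept (retention) and the decarboxylative elimination typical of hydroxyl activation is avoided.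

**Step 7**
Reactants: 9 4-bromo-3,5-difluoroanisole
Product: 10 1-(benzyloxy)-2-bromo-3-fluoro-5-methoxybenzene
Conditions: BnOH (1.0 equiv), NaH, DMF, 60 °C
Reagents that add atoms: benzyl alcohol, OCc1ccccc1
Why: SNAr of one fluoride by benzyl oxide; the ortho bromine and the meta fluorine activate the first substitution, the new alkoxy group slows a second one, and the symmetry of 9 leaves only one possible product.

**Step 8**
Reactants: 10 1-(benzyloxy)-2-bromo-3-fluoro-5-methoxybenzene; 8 (4S)-4-[4-(benzyloxy)-3-(4-bromophenoxy)phenyl]oxetan-2-one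
Product: 13 (2S)-5-(benzyloxy)-2-[4-(benzyloxy)-3-(4-bromophenoxy)phenyl]-7-methoxy-2,3-dihydro-4H-chromen-4-one, via aryllithium 11 (not isolated), via lithium aldolate 12 (not isolated)
Conditions: 10, t-BuLi (2.0 equiv), THF, −78 °C; add 8 (0.95 equiv) in THF, −78 °C; DMPU, −78 → 0 °C; aq NH4Cl
Reagents that add atoms: none
Why: Proposed new method: aryllithium 11 attacks the strained lactone carbonyl (acyl substitution, as organolithiums do with β-lactones), the four-membered ring opens to the lithium aldolate 12, and its oxide displaces the fluoride at C8a ortho to the new aryl ketone, so that C4a/C8a are formally inserted into the acyl–O bond (two-atom ring expansion, 4 → 6). The closest known reaction types are the aryne σ-insertion into the N–C(O) bond of β-lactams and cyclic ureas (same net ring growth) and the stepwise chromanone synthesis by SNAr cyclisation of 1-(2-fluoroaryl)-3-hydroxy ketones. The only ring closed is the pyranone, by 6-exo-trig addition of the oxide to C8a (Meisenheimer complex) followed by loss of fluoride. No stereocentre is created: C2 keeps the (S) configuration of 8 because none of its four bonds is broken (retention). The step needs acyl rather than benzylic attack (hard aryllithium), a single addition (the di-ortho-substituted ketone and its chelated aldolate should resist the equally hindered aryllithium), one regiochemistry (fixed by the bromine of 10: lithium between F and OBn, para to OMe), and SNAr faster than retro-aldol cleavage of 12 or enolisation and E1cB opening of 13, for which low temperature, lithium as counter-ion, DMPU and the absence of excess base are chosen.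

**Step 9**
Reactants: 13 (2S)-5-(benzyloxy)-2-[4-(benzyloxy)-3-(4-bromophenoxy)phenyl]-7-methoxy-2,3-dihydro-4H-chromen-4-one
Product: 14 [4-[2-(benzyloxy)-5-[(2S)-5-(benzyloxy)-7-methoxy-4-oxo-2,3-dihydro-4H-chromen-2-yl]phenoxy]phenyl]boronic acid
Conditions: B2(OH)4, XPhos-Pd-G2 (2 mol %), XPhos, KOAc, EtOH, 80 °C
Reagents that add atoms: tetrahydroxydiboron, OB(O)B(O)O
Why: palladium-catalysed Miyaura-type borylation of the aryl bromide with tetrahydroxydiboron gives the free boronic acid directly under weakly basic (acetate) conditions, which the base-sensitive flavanone centre should tolerate.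

**Step 10**
Reactants: 15 5,7-dihydroxy-4H-chromen-4-one
Product: 16 5,7-bis(benzyloxy)-4H-chromen-4-one
Conditions: BnBr (2.5 equiv), K2CO3, DMF, 70 °C
Reagents that add atoms: benzyl bromide, BrCc1ccccc1
Why: Williamson benzylation of both phenols; the chelated 5-OH needs the higher temperature.

**Step 11**
Reactants: 14 [4-[2-(benzyloxy)-5-[(2S)-5-(benzyloxy)-7-methoxy-4-oxo-2,3-dihydro-4H-chromen-2-yl]phenoxy]phenyl]boronic acid; 16 5,7-bis(benzyloxy)-4H-chromen-4-one
Product: 17 (2S)-5-(benzyloxy)-2-[4-(benzyloxy)-3-[4-[(2S)-5,7-bis(benzyloxy)-4-oxo-2,3-dihydro-4H-chromen-2-yl]phenoxy]phenyl]-7-methoxy-2,3-dihydro-4H-chromen-4-one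
Conditions: [Rh(OH)(cod)]2 (3 mol %), (S)-MeO-F12-BIPHEP (7 mol %), 16 (2 equiv), dioxane/H2O 10:1, 50 °C, no added base
Reagents that add atoms: none
Why: rhodium-catalysed asymmetric 1,4-addition of an arylboronic acid to a chromone (Hayashi–Miyaura reaction); the aryl-rhodium bisphosphine complex should add to one face of C2''=C3'' and set (2''S) under catalyst control, independent of the remote centre, while the electron-poor ligand suppresses 1,2-addition to the ketones.

**Step 12**
Reactants: 17 (2S)-5-(benzyloxy)-2-[4-(benzyloxy)-3-[4-[(2S)-5,7-bis(benzyloxy)-4-oxo-2,3-dihydro-4H-chromen-2-yl]phenoxy]phenyl]-7-methoxy-2,3-dihydro-4H-chromen-4-one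
Product: 18 7-O-methyltetrahydroochnaflavone
Conditions: H2 (1 atm), 10 % Pd/C, EtOAc/MeOH, 25 °C
Reagents that add atoms: none
Why: hydrogenolysis of the four benzyl ethers under neutral conditions, which should neither epimerise the two C2 centres nor open the chromanone rings.

**Compound list**
1 | 3',4'-dihydroxyacetophenone | CC(=O)c1ccc(O)c(O)c1 | starting material
2 | 1-[4-(benzyloxy)-3-hydroxyphenyl]ethan-1-one | CC(=O)c1ccc(OCc2ccccc2)c(O)c1 | intermediate
3 | (4-bromophenyl)boronic acid | OB(O)c1ccc(Br)cc1 | starting material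
4 | 1-[4-(benzyloxy)-3-(4-bromophenoxy)phenyl]ethan-1-one | CC(=O)c1ccc(OCc2ccccc2)c(Oc2ccc(Br)cc2)c1 | intermediate
5 | ethyl 3-[4-(benzyloxy)-3-(4-bromophenoxy)phenyl]-3-oxopropanoate | CCOC(=O)CC(=O)c1ccc(OCc2ccccc2)c(Oc2ccc(Br)cc2)c1 | intermediate
6 | ethyl (3S)-3-[4-(benzyloxy)-3-(4-bromophenoxy)phenyl]-3-hydroxypropanoate | CCOC(=O)C[C@H](O)c1ccc(OCc2ccccc2)c(Oc2ccc(Br)cc2)c1 | intermediate
7 | (3S)-3-[4-(benzyloxy)-3-(4-bromophenoxy)phenyl]-3-hydroxypropanoic acid | OC(=O)C[C@H](O)c1ccc(OCc2ccccc2)c(Oc2ccc(Br)cc2)c1 | intermediate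
8 | (4S)-4-[4-(benzyloxy)-3-(4-bromophenoxy)phenyl]oxetan-2-one | O=C1C[C@@H](c2ccc(OCc3ccccc3)c(Oc3ccc(Br)cc3)c2)O1 | intermediate
9 | 4-bromo-3,5-difluoroanisole | COc1cc(F)c(Br)c(F)c1 | starting material
10 | 1-(benzyloxy)-2-bromo-3-fluoro-5-methoxybenzene | COc1cc(F)c(Br)c(OCc2ccccc2)c1 | intermediate
11 | [2-(benzyloxy)-6-fluoro-4-methoxyphenyl]lithium | [Li]c1c(F)cc(OC)cc1OCc1ccccc1 | intermediate (not isolated)
12 | lithium (1S)-3-[2-(benzyloxy)-6-fluoro-4-methoxyphenyl]-1-[4-(benzyloxy)-3-(4-bromophenoxy)phenyl]-3-oxopropan-1-olate | [Li+].[O-][C@@H](CC(=O)c1c(F)cc(OC)cc1OCc1ccccc1)c1ccc(OCc2ccccc2)c(Oc2ccc(Br)cc2)c1 | intermediate (not isolated)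
13 | (2S)-5-(benzyloxy)-2-[4-(benzyloxy)-3-(4-bromophenoxy)phenyl]-7-methoxy-2,3-dihydro-4H-chromen-4-one | COc1cc(OCc2ccccc2)c2c(c1)O[C@H](c1ccc(OCc3ccccc3)c(Oc3ccc(Br)cc3)c1)CC2=O | intermediate
14 | [4-[2-(benzyloxy)-5-[(2S)-5-(benzyloxy)-7-methoxy-4-oxo-2,3-dihydro-4H-chromen-2-yl]phenoxy]phenyl]boronic acid | COc1cc(OCc2ccccc2)c2c(c1)O[C@H](c1ccc(OCc3ccccc3)c(Oc3ccc(B(O)O)cc3)c1)CC2=O | intermediate
15 | 5,7-dihydroxy-4H-chromen-4-one | O=c1ccoc2cc(O)cc(O)c12 | starting material
16 | 5,7-bis(benzyloxy)-4H-chromen-4-one | O=c1ccoc2cc(OCc3ccccc3)cc(OCc3ccccc3)c12 | intermediate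
17 | (2S)-5-(benzyloxy)-2-[4-(benzyloxy)-3-[4-[(2S)-5,7-bis(benzyloxy)-4-oxo-2,3-dihydro-4H-chromen-2-yl]phenoxy]phenyl]-7-methoxy-2,3-dihydro-4H-chromen-4-one | COc1cc(OCc2ccccc2)c2c(c1)O[C@H](c1ccc(OCc3ccccc3)c(Oc3ccc([C@@H]4CC(=O)c5c(OCc6ccccc6)cc(OCc6ccccc6)cc5O4)cc3)c1)CC2=O | intermediate
18 | 7-O-methyltetrahydroochnaflavone, (2S)-5-hydroxy-2-[4-hydroxy-3-[4-[(2S)-5,7-dihydroxy-4-oxo-2,3-dihydro-4H-chromen-2-yl]phenoxy]phenyl]-7-methoxy-2,3-dihydro-4H-chromen-4-one | COc1cc(O)c2c(c1)O[C@H](c1ccc(O)c(Oc3ccc([C@@H]4CC(=O)c5c(O)cc(O)cc5O4)cc3)c1)CC2=O | target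

**Count**
Total steps: 12. Longest linear sequence: 10 (steps 1–6, 8, 9, 11, 12).

**Steps most likely to fail**

1. Step 8 (Proposed new method). What may go wrong: the lithium aldolate 12 may cleave by retro-aldol before it closes, the product may be enolised by remaining alkoxide and opened by E1cB, or a second aryllithium may add to the ketone; each costs material or enantiopurity. The fallback uses known chemistry and closes the ring under neutral conditions by an intramolecular Mitsunobu etherification with inversion. It sets out from 5. Transfer hydrogenation with the (R,R)-catalyst gives ethyl (3R)-3-[4-(benzyloxy)-3-(4-bromophenoxy)phenyl]-3-hydroxypropanoate F1. Me(MeO)NH·HCl and i-PrMgCl convert it into (3R)-3-[4-(benzyloxy)-3-(4-bromophenoxy)phenyl]-3-hydroxy-N-methoxy-N-methylpropanamide F2. 1-Methoxy-3,5-bis(methoxymethoxy)benzene F3 (from 5-methoxyresorcinol, MOMCl, i-Pr2NEt) is lithiated between its two MOM ethers (n-BuLi, THF, 0 °C) and added in excess to F2 to give (3R)-3-[4-(benzyloxy)-3-(4-bromophenoxy)phenyl]-3-hydroxy-1-[4-methoxy-2,6-bis(methoxymethoxy)phenyl]propan-1-one F4. HCl in MeOH removes both MOM groups to give (3R)-3-[4-(benzyloxy)-3-(4-bromophenoxy)phenyl]-1-(2,6-dihydroxy-4-methoxyphenyl)-3-hydroxypropan-1-one F5. PPh3 and DIAD then close the ring with inversion to (2S)-2-[4-(benzyloxy)-3-(4-bromophenoxy)phenyl]-5-hydroxy-7-methoxy-2,3-dihydro-4H-chromen-4-one F6. With its chelated 5-OH left free, F6 is taken through the conditions of step 9 to [4-[2-(benzyloxy)-5-[(2S)-5-hydroxy-7-methoxy-4-oxo-2,3-dihydro-4H-chromen-2-yl]phenoxy]phenyl]boronic acid F7 and of step 11 to (2S)-2-[4-(benzyloxy)-3-[4-[(2S)-5,7-bis(benzyloxy)-4-oxo-2,3-dihydro-4H-chromen-2-yl]phenoxy]phenyl]-5-hydroxy-7-methoxy-2,3-dihydro-4H-chromen-4-one F8. Hydrogenolysis as in step 12 brings the route back at 18.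

2. Step 11. What may go wrong: insertion into the electron-rich chromone may be slow, so that hydrolytic protodeboronation of the valuable boronic acid wins, or the facial selectivity may be poor. The fallback takes the stereocontrol from a kinetic resolution instead of the C–C bond formation. It sets out from 14 and 16. The addition is run with the more active ligand-free catalyst ([Rh(OH)(cod)]2, dioxane/H2O) and gives 17 mixed with its epimer (2S)-5-(benzyloxy)-2-[4-(benzyloxy)-3-[4-[(2R)-5,7-bis(benzyloxy)-4-oxo-2,3-dihydro-4H-chromen-2-yl]phenoxy]phenyl]-7-methoxy-2,3-dihydro-4H-chromen-4-one F9. Transfer hydrogenation with RuCl(p-cymene)[(R,R)-TsDPEN] and HCO2H/Et3N should reduce only the ketone of the (2R)-configured ring, for which catalyst and substrate preference match. This would give the cis-flavanol (2S)-5-(benzyloxy)-2-[4-(benzyloxy)-3-[4-[(2R,4R)-5,7-bis(benzyloxy)-4-hydroxy-3,4-dihydro-2H-chromen-2-yl]phenoxy]phenyl]-7-methoxy-2,3-dihydro-4H-chromen-4-one F10. Both (2S)-rings of 17 are mismatched and should remain. Chromatography separates the ketone from the alcohol and the route is rejoined at 17.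

3. Step 6. What may go wrong: oligomerisation may take the place of the 4-exo closure, or the lactone may be lost on isolation by ionisation of the electron-rich benzylic C–O bond and decarboxylation to the styrene. The fallback replaces the lactone by an open-chain acyl donor and closes the ring in a separate operation. It sets out from 6. Me(MeO)NH·HCl and i-PrMgCl give (3S)-3-[4-(benzyloxy)-3-(4-bromophenoxy)phenyl]-3-hydroxy-N-methoxy-N-methylpropanamide F11. Its magnesium alkoxide is treated with aryllithium 11 at −78 °C and gives, after aqueous quench, (3S)-1-[2-(benzyloxy)-6-fluoro-4-methoxyphenyl]-3-[4-(benzyloxy)-3-(4-bromophenoxy)phenyl]-3-hydroxypropan-1-one F12. F12 is cyclised by SNAr (Cs2CO3, DMF, 0 °C) and the route is rejoined at 13.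

**Further compounds**
F1 | step 8 | ethyl (3R)-3-[4-(benzyloxy)-3-(4-bromophenoxy)phenyl]-3-hydroxypropanoate | CCOC(=O)C[C@@H](O)c1ccc(OCc2ccccc2)c(Oc2ccc(Br)cc2)c1
F2 | step 8 | (3R)-3-[4-(benzyloxy)-3-(4-bromophenoxy)phenyl]-3-hydroxy-N-methoxy-N-methylpropanamide | CON(C)C(=O)C[C@@H](O)c1ccc(OCc2ccccc2)c(Oc2ccc(Br)cc2)c1
F3 | step 8 | 1-methoxy-3,5-bis(methoxymethoxy)benzene | COCOc1cc(OC)cc(OCOC)c1
F4 | step 8 | (3R)-3-[4-(benzyloxy)-3-(4-bromophenoxy)phenyl]-3-hydroxy-1-[4-methoxy-2,6-bis(methoxymethoxy)phenyl]propan-1-one | COCOc1cc(OC)cc(OCOC)c1C(=O)C[C@@H](O)c1ccc(OCc2ccccc2)c(Oc2ccc(Br)cc2)c1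
F5 | step 8 | (3R)-3-[4-(benzyloxy)-3-(4-bromophenoxy)phenyl]-1-(2,6-dihydroxy-4-methoxyphenyl)-3-hydroxypropan-1-one | COc1cc(O)c(C(=O)C[C@@H](O)c2ccc(OCc3ccccc3)c(Oc3ccc(Br)cc3)c2)c(O)c1
F6 | step 8 | (2S)-2-[4-(benzyloxy)-3-(4-bromophenoxy)phenyl]-5-hydroxy-7-methoxy-2,3-dihydro-4H-chromen-4-one | COc1cc(O)c2c(c1)O[C@H](c1ccc(OCc3ccccc3)c(Oc3ccc(Br)cc3)c1)CC2=O
F7 | step 8 | [4-[2-(benzyloxy)-5-[(2S)-5-hydroxy-7-methoxy-4-oxo-2,3-dihydro-4H-chromen-2-yl]phenoxy]phenyl]boronic acid | COc1cc(O)c2c(c1)O[C@H](c1ccc(OCc3ccccc3)c(Oc3ccc(B(O)O)cc3)c1)CC2=O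
F8 | step 8 | (2S)-2-[4-(benzyloxy)-3-[4-[(2S)-5,7-bis(benzyloxy)-4-oxo-2,3-dihydro-4H-chromen-2-yl]phenoxy]phenyl]-5-hydroxy-7-methoxy-2,3-dihydro-4H-chromen-4-one | COc1cc(O)c2c(c1)O[C@H](c1ccc(OCc3ccccc3)c(Oc3ccc([C@@H]4CC(=O)c5c(OCc6ccccc6)cc(OCc6ccccc6)cc5O4)cc3)c1)CC2=O
F9 | step 11 | (2S)-5-(benzyloxy)-2-[4-(benzyloxy)-3-[4-[(2R)-5,7-bis(benzyloxy)-4-oxo-2,3-dihydro-4H-chromen-2-yl]phenoxy]phenyl]-7-methoxy-2,3-dihydro-4H-chromen-4-one | COc1cc(OCc2ccccc2)c2c(c1)O[C@H](c1ccc(OCc3ccccc3)c(Oc3ccc([C@H]4CC(=O)c5c(OCc6ccccc6)cc(OCc6ccccc6)cc5O4)cc3)c1)CC2=O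
F10 | step 11 | (2S)-5-(benzyloxy)-2-[4-(benzyloxy)-3-[4-[(2R,4R)-5,7-bis(benzyloxy)-4-hydroxy-3,4-dihydro-2H-chromen-2-yl]phenoxy]phenyl]-7-methoxy-2,3-dihydro-4H-chromen-4-one | COc1cc(OCc2ccccc2)c2c(c1)O[C@H](c1ccc(OCc3ccccc3)c(Oc3ccc([C@H]4C[C@@H](O)c5c(OCc6ccccc6)cc(OCc6ccccc6)cc5O4)cc3)c1)CC2=O
F11 | step 6 | (3S)-3-[4-(benzyloxy)-3-(4-bromophenoxy)phenyl]-3-hydroxy-N-methoxy-N-methylpropanamide | CON(C)C(=O)C[C@H](O)c1ccc(OCc2ccccc2)c(Oc2ccc(Br)cc2)c1
F12 | step 6 | (3S)-1-[2-(benzyloxy)-6-fluoro-4-methoxyphenyl]-3-[4-(benzyloxy)-3-(4-bromophenoxy)phenyl]-3-hydroxypropan-1-one | COc1cc(F)c(C(=O)C[C@H](O)c2ccc(OCc3ccccc3)c(Oc3ccc(Br)cc3)c2)c(OCc2ccccc2)c1
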